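## Retrosynthetic overview
1. Target (R)-acetate ⇒ its 3,5-bis(benzyl ether). The last step is neutral hydrogenolysis, which spares the homobenzylic (not benzylic) acetate.
2. The O–acetyl bond and the ArCH2–CH(O) bond are made in one pot. The aryl Grignard from 1,3-bis(benzyloxy)-5-bromobenzene opens (R)-2-undecyloxirane at its CH2, and the alkoxide is trapped with Ac2O.
3. (R)-2-Undecyloxirane ⇒ decylmagnesium bromide + (R)-epichlorohydrin (chiral pool). The only stereocentre is bought and is never a reacting centre.
4. Rings: the benzene ring is bought. The only ring made is the oxirane (step 1), and it is opened again in step 2.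

Assumption: the stereocentre in the given SMILES is (R) by CIP analysis (O > CH2Ar > undecyl > H), and decylmagnesium bromide (1.0 M in Et2O), (R)-epichlorohydrin (≥99 % ee) and 1,3-bis(benzyloxy)-5-bromobenzene are catalogue items.

## Route

Step 1
Reactants: 1 decylmagnesium bromide; 2 (R)-epichlorohydrin
Product: 4 (R)-2-undecyloxirane, via (R)-1-chlorotridecan-2-ol 3 (not isolated)
Conditions: 2 (1.0 equiv), CuI (10 mol %), THF, −40 °C, add 1 (1.1 equiv, Et2O), −40 → 0 °C, 2 h; then H2O, 5 M aq NaOH (3 equiv), 0 °C → rt, 4 h, same flask; Celite, distil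
Reagents that add atoms: none
Why: Cu(I)-catalysed SN2 epoxide opening by the Grignard reagent occurs only at the unsubstituted ring CH2, and the base-induced intramolecular Williamson closure occurs only at CH2Cl, so the C–O stereocentre of 2 is never touched and is carried into 4 as (R).

Step 2
Reactants: 5 1,3-bis(benzyloxy)-5-bromobenzene; 4 (R)-2-undecyloxirane
Product: 8 (R)-1-[3,5-bis(benzyloxy)phenyl]tridecan-2-yl acetate, via aryl Grignard 6 (not isolated), via bromomagnesium alkoxide 7 (not isolated)
Conditions: 5 (1.3 equiv), Mg (1.5 equiv), I2 (cat.), THF, reflux, 1 h; CuI (10 mol %), 4 (1.0 equiv), THF, −30 → 0 °C, 3 h; then Ac2O (4 equiv), DMAP (10 mol %), 0 °C → rt, 2 h; H2O work-up, SiO2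
Reagents that add atoms: acetic anhydride, CC(=O)OC(C)=O; magnesium, [Mg] (kept only in 6 and 7, not in 8)
Why: Grignard formation is followed by Cu(I)-catalysed SN2 opening of the terminal epoxide at its CH2 and in situ O-acylation of the magnesium alkoxide, as in the common Grignard/Ac2O quench, and neither event breaks a bond at the stereocentre, so (R) is retained while the benzyl ethers are inert throughout.

Step 3
Reactants: 8 (R)-1-[3,5-bis(benzyloxy)phenyl]tridecan-2-yl acetate
Product: 9 (R)-1-(3,5-dihydroxyphenyl)tridecan-2-yl acetate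
Conditions: H2 (1 atm), 10 % Pd/C, EtOAc, rt, 4–6 h
Reagents that add atoms: none
Why: Catalytic hydrogenolysis cleaves only the two benzylic C–O bonds of the aryl benzyl ethers, while the homobenzylic secondary acetate and its stereocentre are inert and the neutral aprotic medium excludes acyl transfer or transesterification.

## Compound list
1 | decylmagnesium bromide | CCCCCCCCCC[Mg]Br | starting material
2 | (R)-epichlorohydrin, (2R)-2-(chloromethyl)oxirane | ClC[C@H]1CO1 | starting material
3 | (R)-1-chlorotridecan-2-ol (formed as its Mg alkoxide, freed on the aqueous quench, not isolated) | CCCCCCCCCCC[C@@H](O)CCl | intermediate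
4 | (R)-2-undecyloxirane, (R)-1,2-epoxytridecane | CCCCCCCCCCC[C@@H]1CO1 | intermediate
5 | 1,3-bis(benzyloxy)-5-bromobenzene | Brc1cc(OCc2ccccc2)cc(OCc2ccccc2)c1 | starting material
6 | [3,5-bis(benzyloxy)phenyl]magnesium bromide (not isolated) | Br[Mg]c1cc(OCc2ccccc2)cc(OCc2ccccc2)c1 | intermediate
7 | bromomagnesium (R)-1-[3,5-bis(benzyloxy)phenyl]tridecan-2-olate (not isolated) | CCCCCCCCCCC[C@H](Cc1cc(OCc2ccccc2)cc(OCc2ccccc2)c1)O[Mg]Br | intermediate
8 | (R)-1-[3,5-bis(benzyloxy)phenyl]tridecan-2-yl acetate | CCCCCCCCCCC[C@H](Cc1cc(OCc2ccccc2)cc(OCc2ccccc2)c1)OC(C)=O | intermediate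
9 | (R)-1-(3,5-dihydroxyphenyl)tridecan-2-yl acetate (CNP0241330.1) | CCCCCCCCCCC[C@H](Cc1cc(O)cc(O)c1)OC(C)=O | target

## Totals and risks
Total step count: 3. Longest linear sequence: 3 (1 + 2 → 4 → 8 → 9).

**Most likely to fail: step 2.** Three operations share one flask. The risks are sluggish Mg insertion, MgBr2-induced bromohydrin formation and incomplete acylation.

The fallback sets out from 5 (with 4 as partner) and comes back at 8. It uses no preformed aryl-metal and joins the two electrophiles by Ni-catalysed reductive cross-electrophile coupling. The conditions are NiCl2·glyme/2,2'-bipyridine (10 mol %), NaI (25 mol %), Et3N·HCl and Zn in DMPU at rt.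

Iodide opens 4 at the terminal CH2 to transient (R)-1-iodotridecan-2-ol F1, which is arylated at that same carbon, so the carbinol centre is untouched. This gives (R)-1-[3,5-bis(benzyloxy)phenyl]tridecan-2-ol F2. F2 is isolated, its ee is checked, and it is acetylated in a separate operation (Ac2O, pyridine, DMAP, CH2Cl2, rt) to 8.

**Second: step 1.** Halide attack on epichlorohydrin can scramble it and erode the ee, and over-addition is possible.

The fallback sets out from 1 and comes back at 4. It replaces chiral-pool transfer by kinetic resolution: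
- Allylation of 1 with allyl bromide (THF, 0 °C → rt) gives tridec-1-ene F3, which can also be bought.
- Prilezhaev epoxidation (mCPBA, CH2Cl2) gives racemic 2-undecyloxirane F4.
- Jacobsen hydrolytic kinetic resolution with (R,R)-(salen)Co(III)OAc (0.5 mol %) and H2O (0.55 equiv) hydrolyses the (S)-enantiomer. It leaves 4 in >99 % ee (at most 50 % yield), which is separated by distillation.

**Third: step 3.** Cu or iodide traces may poison the catalyst, or the reaction may stall at the mono-benzyl ether.

The fallback sets out from 8 and comes back at 9. It replaces reductive cleavage by Lewis-acid dealkylation. BCl3 (4 equiv) with pentamethylbenzene (6 equiv) as a non-basic benzyl-cation scavenger in CH2Cl2 at −78 °C gives (R)-1-{3,5-bis[(dichloroboranyl)oxy]phenyl}tridecan-2-yl acetate F5. An aqueous quench hydrolyses F5 to 9. The alkyl acetate survives at this temperature.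

## Further compounds
F1 | step 2 | (R)-1-iodotridecan-2-ol | CCCCCCCCCCC[C@@H](O)CI
F2 | step 2 | (R)-1-[3,5-bis(benzyloxy)phenyl]tridecan-2-ol | CCCCCCCCCCC[C@H](Cc1cc(OCc2ccccc2)cc(OCc2ccccc2)c1)O
F3 | step 1 | tridec-1-ene | CCCCCCCCCCCC=C
F4 | step 1 | racemic 2-undecyloxirane | CCCCCCCCCCCC1CO1
F5 | step 3 | (R)-1-{3,5-bis[(dichloroboranyl)oxy]phenyl}tridecan-2-yl acetate | CCCCCCCCCCC[C@H](Cc1cc(OB(Cl)Cl)cc(OB(Cl)Cl)c1)OC(C)=O
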